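**Retrosynthetic overview**
1. The tetronic acid ring is made last, by Dieckmann closure of an E α-(propanoyloxy)acrylate methyl ester; this latent tetronic acid carries the (5E)-ylidene geometry and needs no protecting group.
2. Key disconnection: both σ-bonds flanking the side-chain unit C5′–C8′ (C4′–C5′ and C8′–C9′) are cut at once, giving primary iodide 10, isoprene 19 and E-alkenyl iodide 18; a nickel-catalysed reductive three-component coupling joins them.
3. Enabling feature: C5′H2–C6′(CH3)=C7′H–C8′H2 is a head-to-tail isoprene residue lying between a saturated CH2 and the sp2 CH of the next alkene (a skipped diene), so it can enter as isoprene itself; its methyl makes one allyl terminus tertiary, which steers radical attack, 1,4-coupling and E geometry.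
4. The E enol ester comes from an E-enoate by syn-dihydroxylation, inversion at C3 by bromide (acyloxonium opening) and anti-E2; the one stereocentre comes from asymmetric hydrogenation of α-methylene-γ-butyrolactone.
5. Ring order: the furan is bought (3-bromofuran); the only ring formed is the tetronic acid (step 14).

Key step: step 13

Remark: the ylidene alkene is taken as drawn, (5E), side chain syn to C4–OH; this is normally the less stable geometry of a 5-ylidene tetronic acid, so it is set stereospecifically and not by equilibration. Locants C1′–C13′ count the side chain from the ylidene carbon.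

**Route**

Step 1
Reactants: 1 α-methylene-γ-butyrolactone (3-methylideneoxolan-2-one)
Product: 2 (3S)-3-methyloxolan-2-one
Conditions: H2 (100 atm), Ru2Cl4[(R)-BINAP]2·NEt3 (0.2 mol %), CH2Cl2, 50 °C
Reagents that add atoms: none
Why: Ru–BINAP asymmetric hydrogenation of an exocyclic α-methylene lactone, in which the chiral catalyst selects the enantioface and sets C3 as S; (R)-BINAP is the antipode expected for this sense, to be confirmed by the sign of rotation of 2 before it is carried on.

Step 2
Reactants: 2 (3S)-3-methyloxolan-2-one
Product: 3 (3S)-3-methyloxolan-2-ol (anomer mixture)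
Conditions: DIBAL-H (1.1 equiv), CH2Cl2, −78 °C; aq Rochelle salt
Reagents that add atoms: none
Why: Half-reduction of a γ-lactone to the lactol (the tetrahedral aluminate is stable at −78 °C) should leave the α-stereocentre untouched.

Step 3
Reactants: 3 (3S)-3-methyloxolan-2-ol
Product: 4 methyl (2E,4S)-6-hydroxy-4-methylhex-2-enoate
Conditions: Ph3P=CHCO2Me (1.3 equiv), toluene, 60 °C
Reagents that add atoms: methyl (triphenylphosphoranylidene)acetate, COC(=O)C=P(c1ccccc1)(c1ccccc1)c1ccccc1
Why: Wittig olefination of the open hydroxy-aldehyde form of the lactol with a stabilised ylide should be E-selective, and the neutral conditions should spare the α-methyl centre and avoid oxa-Michael closure.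

Step 4
Reactants: 4 methyl (2E,4S)-6-hydroxy-4-methylhex-2-enoate
Product: 5 methyl (2E,4S)-6-chloro-4-methylhex-2-enoate
Conditions: PPh3, NCS, CH2Cl2, 0 °C → rt
Reagents that add atoms: N-chlorosuccinimide, O=C1CCC(=O)N1Cl
Why: Appel-type chlorination (SN2 on the alkoxyphosphonium ion) gives a primary chloride that should be inert in steps 5–7, where a free hydroxyl would trap the acyloxonium ion and an iodide would be displaced by the C3 hydroxyl.

Step 5
Reactants: 5 methyl (2E,4S)-6-chloro-4-methylhex-2-enoate
Product: 6 methyl (2S,3R,4S)-6-chloro-2,3-dihydroxy-4-methylhexanoate (plus its 2R,3S,4S diastereomer; both 2,3-syn)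
Conditions: OsO4 (2 mol %), NMO (1.5 equiv), acetone/H2O 5:1, rt
Reagents that add atoms: N-methylmorpholine N-oxide, C[N+]1([O-])CCOCC1; water, O
Why: Upjohn syn-dihydroxylation of the E-enoate can give only 2,3-syn diols, and the two face isomers converge in step 7, where C2 and C3 become sp2 again.

Step 6
Reactants: 6 methyl (2S,3R,4S)-6-chloro-2,3-dihydroxy-4-methylhexanoate (and diastereomer)
Product: 8 methyl (2R,3S,4S)-3-bromo-6-chloro-4-methyl-2-(propanoyloxy)hexanoate (plus its 2S,3R,4S diastereomer; both 2,3-anti), via cyclic orthoester 7 (not isolated)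
Conditions: EtC(OEt)3 (1.3 equiv), PPTS (cat.), CH2Cl2, rt; evaporate; TMSBr (1.3 equiv), CH2Cl2, 0 °C → rt
Reagents that add atoms: triethyl orthopropanoate, CCC(OCC)(OCC)OCC; bromotrimethylsilane, C[Si](C)(C)Br
Why: Vicinal diol → acyloxy halide conversion: the cyclic orthoester ionises to a 2-ethyl-1,3-dioxolan-2-ylium ion, which bromide should open at C3 (the carbon remote from the ester) with inversion, placing the propanoate on O2 and turning the syn diol into the anti acyloxy bromide.

Step 7
Reactants: 8 methyl (2R,3S,4S)-3-bromo-6-chloro-4-methyl-2-(propanoyloxy)hexanoate (and diastereomer)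
Product: 9 methyl (2E,4S)-6-chloro-4-methyl-2-(propanoyloxy)hex-2-enoate
Conditions: DBU (1.2 equiv), CH2Cl2, 0 °C
Reagents that add atoms: none
Why: E2 anti-elimination of HBr (H2 antiperiplanar to Br) from the 2,3-anti isomer should give the E enol ester with C4 syn to CO2Me, as in the route from allo-threonine derivatives to E-dehydroamino esters; DBU is too weak to form the free enolate, which should suppress E1cB leakage to the Z isomer.

Step 8
Reactants: 9 methyl (2E,4S)-6-chloro-4-methyl-2-(propanoyloxy)hex-2-enoate
Product: 10 methyl (2E,4S)-6-iodo-4-methyl-2-(propanoyloxy)hex-2-enoate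
Conditions: NaI (5 equiv), acetone, reflux, dark
Reagents that add atoms: sodium iodide, [Na+].[I-]
Why: Finkelstein exchange at the unhindered primary chloride, driven by precipitation of NaCl, provides the radical precursor.

Step 9
Reactants: 11 pent-4-yn-1-ol
Product: 13 (4E)-5-iodo-4-methylpent-4-en-1-ol, via alkenylalane 12 (not isolated)
Conditions: Me3Al (3 equiv), Cp2ZrCl2 (0.3 equiv), CH2Cl2, 0 °C → rt; I2, THF, −30 → 0 °C; aq K2CO3
Reagents that add atoms: trimethylaluminium, C[Al](C)C; iodine, II
Why: Zirconium-catalysed carboalumination adds CH3 and Al syn with Al on the terminal carbon, and iodinolysis with retention should give the E vinyl iodide.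

Step 10
Reactants: 13 (4E)-5-iodo-4-methylpent-4-en-1-ol
Product: 14 (4E)-5-iodo-4-methylpent-4-enal
Conditions: Dess–Martin periodinane (1.2 equiv), NaHCO3, CH2Cl2, 0 °C → rt
Reagents that add atoms: none
Why: Dess–Martin oxidation of a primary alcohol stops at the aldehyde and should not touch the vinyl iodide.

Step 11
Reactants: 15 3-bromofuran; 14 (4E)-5-iodo-4-methylpent-4-enal
Product: 17 (4E)-1-(furan-3-yl)-5-iodo-4-methylpent-4-en-1-ol (racemic), via 3-furyllithium 16 (not isolated)
Conditions: 15 (1.3 equiv), n-BuLi (1.2 equiv), THF, −78 °C, 20 min; 14, −78 °C; aq NH4Cl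
Reagents that add atoms: none
Why: Br/Li exchange at −78 °C (cold enough to stop isomerisation to 2-lithiofuran; no n-BuLi left to attack the vinyl iodide) and 1,2-addition to the aldehyde; the new carbinol centre is racemic and is removed in step 12.

Step 12
Reactants: 17 (4E)-1-(furan-3-yl)-5-iodo-4-methylpent-4-en-1-ol
Product: 18 (4E)-1-(furan-3-yl)-5-iodo-4-methylpent-4-en-1-one
Conditions: Dess–Martin periodinane (1.3 equiv), NaHCO3, CH2Cl2, 0 °C → rt
Reagents that add atoms: none
Why: Buffered Dess–Martin oxidation of the furyl carbinol should give the 3-furyl ketone without harm to the furan or the vinyl iodide.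

Step 13
Reactants: 10 methyl (2E,4S)-6-iodo-4-methyl-2-(propanoyloxy)hex-2-enoate; 19 isoprene (2-methylbuta-1,3-diene); 18 (4E)-1-(furan-3-yl)-5-iodo-4-methylpent-4-en-1-one
Product: 20 methyl (2E,4S,8E,11E)-15-(furan-3-yl)-4,8,12-trimethyl-15-oxo-2-(propanoyloxy)pentadeca-2,8,11-trienoate
Conditions: NiBr2·glyme (10 mol %), dtbbpy (12 mol %), Mn (3 equiv), isoprene (15 equiv), DMA, 25 °C, sealed vessel; 10 (1.5 equiv) added over 4 h
Reagents that add atoms: none
Why: Proposed new method: Ni(0)/dtbbpy, formed from NiBr2 and Mn, should insert into the C(sp2)–I bond of 18 with retention, while Ni(I) abstracts iodine from the primary iodide 10; the C6 radical of 10, met by a large excess of isoprene, should add to C1 of the diene (the CH2 next to the methyl-bearing carbon, giving the allyl radical with a tertiary and a primary terminus) and so form the CH2–CH2 bond, after which the allyl radical is captured by the alkenylnickel(II) species and reductive elimination at the primary terminus (C4 of isoprene) forms the second C–C bond and returns Ni(I), which Mn reduces. The closest known reaction types are the nickel-catalysed reductive three-component alkyl/aryl or alkyl/alkenyl dicarbofunctionalisation of alkenes (alkyl iodide, alkene, C(sp2) halide, Mn or Zn) and the nickel-catalysed radical 1,4-dicarbofunctionalisation of 1,3-dienes; what is new is the combination of an unactivated primary iodide, isoprene and an alkenyl iodide. No ring is closed and no stereocentre is made, and C4 of 10, two carbons from the radical, should be untouched. The new trisubstituted alkene should be E because the radical adds to s-trans isoprene and the allyl unit can exchange its CH3 and CH2R groups only through a σ-bond from nickel to the tertiary terminus, and the 1,4 mode should win because coupling at that terminus would build a quaternary carbon. The step needs three-component over direct two-component coupling, secured by 15 equiv of isoprene (addition of a primary radical to the diene outruns its capture by nickel at low catalyst concentration) and by slow addition of 10; the choice between the two iodides rests on the usual divide between oxidative addition at sp2 carbon and halogen abstraction at sp3 carbon.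

Step 14
Reactants: 20 methyl (2E,4S,8E,11E)-15-(furan-3-yl)-4,8,12-trimethyl-15-oxo-2-(propanoyloxy)pentadeca-2,8,11-trienoate
Product: 21 (5E)-5-[(2S,6E,9E)-13-(furan-3-yl)-2,6,10-trimethyl-13-oxotrideca-6,9-dien-1-ylidene]-4-hydroxy-3-methylfuran-2(5H)-one (CNP0018619.1)
Conditions: LiHMDS (3.3 equiv), THF, −78 → −20 °C; cold 1 M HCl to pH 3; work-up in dim light
Reagents that add atoms: none
Why: Dieckmann (Claisen) cyclisation in which the propanoate enolate attacks the neighbouring methyl ester (5-exo-trig) to close the 3-methyltetronic acid ring; the C2=C3 alkene of 20 is not involved, so its E geometry should pass to the ylidene, and the extra base holds the furyl ketone as its lithium enolate until the quench.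

**Compound list**
1 | α-methylene-γ-butyrolactone (3-methylideneoxolan-2-one) | C=C1CCOC1=O | starting material
2 | (3S)-3-methyloxolan-2-one | O=C1[C@@H](C)CCO1 | intermediate
3 | (3S)-3-methyloxolan-2-ol (anomer mixture) | OC1[C@@H](C)CCO1 | intermediate
4 | methyl (2E,4S)-6-hydroxy-4-methylhex-2-enoate | COC(=O)/C=C/[C@@H](C)CCO | intermediate
5 | methyl (2E,4S)-6-chloro-4-methylhex-2-enoate | COC(=O)/C=C/[C@@H](C)CCCl | intermediate
6 | methyl (2S,3R,4S)-6-chloro-2,3-dihydroxy-4-methylhexanoate (formed with its 2R,3S,4S diastereomer) | COC(=O)[C@@H](O)[C@H](O)[C@@H](C)CCCl | intermediate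
7 | methyl (4S,5R)-5-[(2S)-4-chlorobutan-2-yl]-2-ethoxy-2-ethyl-1,3-dioxolane-4-carboxylate (cyclic orthoester; C2 epimers; and the 4R,5S series) | COC(=O)[C@@H](OC1(CC)OCC)[C@H](O1)[C@@H](C)CCCl | intermediate (not isolated)
8 | methyl (2R,3S,4S)-3-bromo-6-chloro-4-methyl-2-(propanoyloxy)hexanoate (formed with its 2S,3R,4S diastereomer) | COC(=O)[C@@H](OC(=O)CC)[C@@H](Br)[C@@H](C)CCCl | intermediate
9 | methyl (2E,4S)-6-chloro-4-methyl-2-(propanoyloxy)hex-2-enoate | COC(=O)/C(=C\[C@@H](C)CCCl)OC(=O)CC | intermediate
10 | methyl (2E,4S)-6-iodo-4-methyl-2-(propanoyloxy)hex-2-enoate | COC(=O)/C(=C\[C@@H](C)CCI)OC(=O)CC | intermediate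
11 | pent-4-yn-1-ol | C#CCCCO | starting material
12 | (E)-[5-(dimethylalumanyloxy)-2-methylpent-1-en-1-yl]dimethylalumane | C[Al](C)/C=C(\C)CCCO[Al](C)C | intermediate (not isolated)
13 | (4E)-5-iodo-4-methylpent-4-en-1-ol | OCCC/C(C)=C/I | intermediate
14 | (4E)-5-iodo-4-methylpent-4-enal | O=CCC/C(C)=C/I | intermediate
15 | 3-bromofuran | Brc1ccoc1 | starting material
16 | 3-furyllithium | [Li]c1ccoc1 | intermediate (not isolated)
17 | (4E)-1-(furan-3-yl)-5-iodo-4-methylpent-4-en-1-ol (racemic) | OC(CC/C(C)=C/I)c1ccoc1 | intermediate
18 | (4E)-1-(furan-3-yl)-5-iodo-4-methylpent-4-en-1-one | O=C(CC/C(C)=C/I)c1ccoc1 | intermediate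
19 | isoprene (2-methylbuta-1,3-diene) | C=CC(C)=C | starting material
20 | methyl (2E,4S,8E,11E)-15-(furan-3-yl)-4,8,12-trimethyl-15-oxo-2-(propanoyloxy)pentadeca-2,8,11-trienoate | COC(=O)/C(=C\[C@@H](C)CCC/C(C)=C/C/C=C(\C)CCC(=O)c1ccoc1)OC(=O)CC | intermediate
21 | (5E)-5-[(2S,6E,9E)-13-(furan-3-yl)-2,6,10-trimethyl-13-oxotrideca-6,9-dien-1-ylidene]-4-hydroxy-3-methylfuran-2(5H)-one | CC1=C(O)/C(=C\[C@@H](C)CCC/C(C)=C/C/C=C(\C)CCC(=O)c2ccoc2)OC1=O | target

**Count and risks**

Total steps: 14. Longest linear sequence: 10 steps (steps 1–8, 13, 14); the alkenyl iodide branch is 4 steps (9–12).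

Steps most likely to fail:

1. Step 13 (proposed new method). What may go wrong: direct alkyl–alkenyl coupling without uptake of isoprene, attack of the radical at the other diene terminus (which would move the methyl group to C9 of 20), coupling at the tertiary allyl terminus, or oligomerisation of isoprene on nickel. The fallback uses known chemistry, sets out from 18 and comes back at 20. Miyaura borylation of 18 (B2pin2, PdCl2(dppf), KOPh, toluene, 50 °C) should give the E-alkenyl boronate F1. Palladium(0)-catalysed 1,4-coupling of F1 with commercial 2-methyl-2-vinyloxirane (Pd(PPh3)4, THF/H2O, rt; SN2′ opening through the π-allyl alkoxide) should give the (4E,7E)-dienol F2. Methyl chloroformate and pyridine convert F2 into the allylic methyl carbonate F3. Nickel-catalysed reductive allylation of the alkyl iodide 10 with F3 (NiCl2·glyme, bipyridine ligand, Zn, MgCl2, pyridine, DMA, rt), in which the alkyl group enters at the unsubstituted allyl terminus, should then give 20.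

2. Step 6. What may go wrong: slow or misdirected opening of the dioxolanylium ion (attack at C2, or elimination, because C3 is flanked by the C4 branch), and with it loss of the 2,3-anti relationship on which the alkene geometry depends. The fallback sets out from 6 and comes back at 9, so it also replaces the base-induced elimination of step 7. Diol 6 is converted with SOCl2/Et3N into the cyclic sulfite F4 and oxidised (RuCl3 cat., NaIO4, MeCN/H2O) to the cyclic sulfate F5. Caesium propanoate in DMF should open F5 at C2 (α to the ester, inversion) to give the C3 sulfate monoester F6, which is hydrolysed in the same flask (cat. H2SO4, THF, a little water) to the 2,3-anti hydroxy propanoate F7. Anti-dehydration of F7 with Martin sulfurane (CH2Cl2, 0 °C → rt), the non-basic method used to turn allo-threonine derivatives into E-dehydroamino esters, should give 9.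

3. Step 14. What may go wrong: enolisation of the furyl ketone followed by acyl transfer from the enol ester between molecules, or γ-deprotonation at C4 with loss of the alkene geometry and of the stereocentre; the E ylidene may also drift to Z on acidic or bright work-up. The fallback sets out from 20 and comes back at 21. The ketone is masked as the dioxolane F8 (1,2-bis(trimethylsiloxy)ethane, TMSOTf cat., CH2Cl2, −78 → −20 °C). The Dieckmann closure is then run with only 2.2 equiv LiHMDS at −78 °C to give the ketal tetronic acid F9. The ketone is released with PPTS in wet acetone at 40 °C.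

Further compounds
F1 | step 13 | (4E)-1-(furan-3-yl)-4-methyl-5-(4,4,5,5-tetramethyl-1,3,2-dioxaborolan-2-yl)pent-4-en-1-one | O=C(CC/C(C)=C/B1OC(C)(C)C(C)(C)O1)c1ccoc1
F2 | step 13 | (4E,7E)-1-(furan-3-yl)-9-hydroxy-4,8-dimethylnona-4,7-dien-1-one | O=C(CC/C(C)=C/C/C=C(\C)CO)c1ccoc1
F3 | step 13 | (2E,5E)-9-(furan-3-yl)-2,6-dimethyl-9-oxonona-2,5-dien-1-yl methyl carbonate | O=C(CC/C(C)=C/C/C=C(\C)COC(=O)OC)c1ccoc1
F4 | step 6 | methyl (4S,5R)-5-[(2S)-4-chlorobutan-2-yl]-1,3,2-dioxathiolane-4-carboxylate 2-oxide (and the 4R,5S series) | COC(=O)[C@@H](OS1=O)[C@H](O1)[C@@H](C)CCCl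
F5 | step 6 | methyl (4S,5R)-5-[(2S)-4-chlorobutan-2-yl]-1,3,2-dioxathiolane-4-carboxylate 2,2-dioxide (and the 4R,5S series) | COC(=O)[C@@H](OS1(=O)=O)[C@H](O1)[C@@H](C)CCCl
F6 | step 6 | caesium (2R,3R,4S)-6-chloro-1-methoxy-4-methyl-1-oxo-2-(propanoyloxy)hexan-3-yl sulfate (and the 2S,3S,4S isomer) | COC(=O)[C@H](OC(=O)CC)[C@H](OS(=O)(=O)[O-])[C@@H](C)CCCl.[Cs+]
F7 | step 6 | methyl (2R,3R,4S)-6-chloro-3-hydroxy-4-methyl-2-(propanoyloxy)hexanoate (and the 2S,3S,4S isomer; both 2,3-anti) | COC(=O)[C@H](OC(=O)CC)[C@H](O)[C@@H](C)CCCl
F8 | step 14 | methyl (2E,4S,8E,11E)-14-[2-(furan-3-yl)-1,3-dioxolan-2-yl]-4,8,12-trimethyl-2-(propanoyloxy)tetradeca-2,8,11-trienoate | COC(=O)/C(=C\[C@@H](C)CCC/C(C)=C/C/C=C(\C)CCC1(OCCO1)c1ccoc1)OC(=O)CC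
F9 | step 14 | (5E)-5-[(2S,6E,9E)-12-[2-(furan-3-yl)-1,3-dioxolan-2-yl]-2,6,10-trimethyldodeca-6,9-dien-1-ylidene]-4-hydroxy-3-methylfuran-2(5H)-one | CC1=C(O)/C(=C\[C@@H](C)CCC/C(C)=C/C/C=C(\C)CCC2(OCCO2)c2ccoc2)OC1=O
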